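**Plan**

1. Numbering (daucane): C1 is the ring-fusion carbon with the angular methyl, C2/C3 are CH2, C4 is the isopropyl carbinol, C5 the ring-fusion CH, C6 the ester carbon, C7 a CH2, C8 the methyl carbinol, C9=C10 the alkene; the seven-membered ring is C1–C5–C6–C7–C8–C9–C10.
2. Enabling feature: this ring has oxygen on C6, a lone CH2 at C7 and a methyl on C8, so it maps onto a siloxycyclopropane C6–C7–C8 flanked by the cyclopentene C5=C1 and a vinyl group C9=C10.
3. Retrosynthetic cuts, in order: the vanilloyl C6–O ester; C8–OH/C9=C10 back to a C8=C9 alkene; ring bond C1–C10 (with C6–C8 restored) to the divinylcyclopropane; the cyclopropane CH2 (C7); C5–C6 to a tiglyl unit; C4–isopropyl.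
4. Forward: the five-membered ring is bought as 3-methylcyclopentenone, C4 is set by isopropyl addition, C5 is acylated, the silyl dienol ether is cyclopropanated, and the Cope rearrangement closes the seven-membered ring last; redox adjustment and esterification follow.
5. Stereochemistry: C4 from a chiral titanium catalyst; the cyclopropane, and through it quaternary C1, from C4–OH-directed cyclopropanation; C5 from protonation to the trans-fused ketone; C6 from C4–OH-directed hydride delivery; C8 from C6–OH-directed epoxidation.

Key step: step 7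

Assumption: β is the face of the C1 methyl and α the opposite face; in step 2 the ligand antipode that sends isopropyl to the Re face of ketone 2 is the one used.

**Route**

Step 1
Reactants: 1 3-methylcyclopent-2-en-1-one
Product: 2 2-iodo-3-methylcyclopent-2-en-1-one
Conditions: I2 (1.5 equiv), pyridine/CH2Cl2 1:1, 0 °C to rt
Reagents that add atoms: iodine, II
Why: α-Iodination of the enone by conjugate addition of pyridine, iodination of the enolate and loss of pyridine (Baylis–Hillman-type addition–elimination) puts the halogen on the future C5 and keeps the carbonyl for step 2; no stereocentre is formed.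

Step 2
Reactants: 2 2-iodo-3-methylcyclopent-2-en-1-one; 3 diisopropylzinc
Product: 4 (1R)-2-iodo-3-methyl-1-(propan-2-yl)cyclopent-2-en-1-ol
Conditions: iPr2Zn (2 equiv), Ti(OiPr)4 (1.2 equiv), bis(sulfonamide) diol ligand from trans-cyclohexane-1,2-diamine and 10-camphorsulfonyl chloride (10 mol %), toluene/hexane, rt; aq NH4Cl
Reagents that add atoms: none
Why: Titanium-promoted catalytic asymmetric 1,2-addition of a dialkylzinc to an α-substituted cyclic enone: the α-iodine makes the two flanks of the carbonyl unlike, the chiral bis(sulfonamide)–titanium complex passes isopropyl to the Re face, and C4 is set as R.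

Step 3
Reactants: 5 tigloyl chloride; 6 N,O-dimethylhydroxylamine hydrochloride
Product: 7 (2E)-N-methoxy-N,2-dimethylbut-2-enamide
Conditions: pyridine (2.2 equiv), CH2Cl2, 0 °C to rt
Reagents that add atoms: none
Why: Acylation of the hydroxylamine nitrogen by the acid chloride (Schotten–Baumann-type amide formation) gives the Weinreb amide with the (E)-alkene untouched.

Step 4
Reactants: 4 (1R)-2-iodo-3-methyl-1-(propan-2-yl)cyclopent-2-en-1-ol; 7 (2E)-N-methoxy-N,2-dimethylbut-2-enamide
Product: 9 (2E)-1-[(5R)-5-hydroxy-2-methyl-5-(propan-2-yl)cyclopent-1-en-1-yl]-2-methylbut-2-en-1-one, via dilithiated cyclopentenol 8 (not isolated)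
Conditions: t-BuLi (3.1 equiv), Et2O, −78 °C; then 7, −78 to 0 °C; aq NH4Cl; chromatography on Et3N-deactivated silica
Reagents that add atoms: none
Why: One equivalent of t-BuLi deprotonates the alcohol and two more carry out iodine–lithium exchange, and the alkenyllithium adds only once to the amide because the N-methoxy chelate holds the tetrahedral adduct until work-up (Weinreb ketone synthesis); C4 is not touched, no stereocentre is formed, and acid is avoided because the product is a divinyl ketone prone to Nazarov cyclisation.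

Step 5
Reactants: 9 (2E)-1-[(5R)-5-hydroxy-2-methyl-5-(propan-2-yl)cyclopent-1-en-1-yl]-2-methylbut-2-en-1-one
Product: 11 (1R)-2-[(1E)-1-{[tert-butyl(dimethyl)silyl]oxy}-2-methylbuta-1,3-dien-1-yl]-3-methyl-1-(propan-2-yl)cyclopent-2-en-1-ol, via dipotassium alkoxide dienolate 10 (not isolated)
Conditions: 9 added to KN(SiMe3)2 (2.3 equiv), THF/DMPU, −78 °C; then TBSCl (1.1 equiv), −78 to −20 °C; aq NH4Cl
Reagents that add atoms: tert-butyldimethylsilyl chloride, CC(C)(C)[Si](C)(C)Cl
Why: Excess amide base forms the C4 alkoxide and then removes a proton from the tiglyl γ-methyl (C10) of the planar enone arm, the twisted, alkoxide-bearing cyclopentenyl arm being neither conjugated nor acidified, and TBSCl silylates the dienolate oxygen but not the hindered tertiary alkoxide (vinylogous enolisation/O-silylation); reaction through the s-trans enone conformer, with the carbonyl oxygen beside the C8 methyl and the bulky cyclopentenyl beside the small C9 hydrogen, should give the (E)-enol ether in which vinyl and cyclopentenyl are cis.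

Step 6
Reactants: 11 (1R)-2-[(1E)-1-{[tert-butyl(dimethyl)silyl]oxy}-2-methylbuta-1,3-dien-1-yl]-3-methyl-1-(propan-2-yl)cyclopent-2-en-1-ol
Product: 12 (1R)-2-[(1S,2R)-1-{[tert-butyl(dimethyl)silyl]oxy}-2-ethenyl-2-methylcyclopropyl]-3-methyl-1-(propan-2-yl)cyclopent-2-en-1-ol
Conditions: Et2Zn (3 equiv), CH2I2 (3 equiv), CH2Cl2, −20 to 0 °C; aq NH4Cl
Reagents that add atoms: diiodomethane, ICI
Why: Simmons–Smith cyclopropanation (Et2Zn/CH2I2 carbenoid) is stereospecific and favours the most electron-rich alkene, the silyl enol ether C6=C8, and the zinc alkoxide of the C4 hydroxyl hands CH2 to the face of that alkene turned toward C4 in the rotamer that has C8 on the hydroxyl side of the ring, which sets the cyclopropane as (1S,2R) with vinyl and cyclopentenyl cis.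

Step 7
Reactants: 12 (1R)-2-[(1S,2R)-1-{[tert-butyl(dimethyl)silyl]oxy}-2-ethenyl-2-methylcyclopropyl]-3-methyl-1-(propan-2-yl)cyclopent-2-en-1-ol
Product: 13 (1R,4R)-6-{[tert-butyl(dimethyl)silyl]oxy}dauca-5,8-dien-4-ol
Conditions: toluene (0.02 M, degassed, base-washed glass), 110 °C, sealed tube
Reagents that add atoms: none
Why: On heating, the cyclopentene C5=C1 and the vinyl group C9=C10, held cis on the three-membered ring, fold back over it in a boat transition state in which C6–C8 breaks as C1–C10 forms, a concerted [3,3]-sigmatropic shift driven by release of cyclopropane strain and eased by the siloxy donor on C6. The closest known reaction type is the divinylcyclopropane–cycloheptadiene (Cope) rearrangement of 1-siloxy-2-vinylcyclopropyl cycloalkenes to fused hydroazulenes. The seven-membered ring (C1, C5, C6, C7, C8, C9, C10) closes by sigmatropic ring expansion of the cyclopropane, not by a polar exo or endo cyclisation, and arrives as the 1,4-diene with C5=C6 as silyl enol ether and C8=C9 carrying the methyl. The one new stereocentre, quaternary C1, is controlled by the (1S,2R) cyclopropane: only the rotamer with C1 over the small ring can react, so C10 bonds to a single face of C1 and gives 1R, with the methyl on the same face as the C4 hydroxyl. The step needs the cis-divinyl isomer and must tolerate a fully substituted terminus whose methyl points at the cyclopropane CH2; the first is secured by the (E)-enol ether geometry carried stereospecifically through step 6, the second by strain release and the oxygen donor. No alkyl group sits cis to an alkene on the neighbouring ring carbon, so a 1,5-hydrogen shift cannot compete.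

Step 8
Reactants: 13 (1R,4R)-6-{[tert-butyl(dimethyl)silyl]oxy}dauca-5,8-dien-4-ol
Product: 14 (1R,4R,5R)-4-hydroxydauc-8-en-6-one
Conditions: Bu4NF (1.2 equiv), AcOH (1.2 equiv), THF, 0 °C
Reagents that add atoms: none
Why: Fluoride removes the silyl group from the enol ether and acetic acid protonates C5 on the face away from the angular C1 methyl, giving the trans-fused ketone (H-5 α), which should also be the more stable epimer because the C4 hydroxyl can hydrogen-bond to the C6 carbonyl and the isopropyl group stays clear of C6; the buffered medium avoids the alkoxide needed for retro-aldol opening of this β-hydroxy ketone (fluoride desilylation of a silyl enol ether).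

Step 9
Reactants: 14 (1R,4R,5R)-4-hydroxydauc-8-en-6-one
Product: 15 (1R,4R,5S,6S)-dauc-8-ene-4,6-diol
Conditions: Me4NBH(OAc)3 (5 equiv), MeCN/AcOH 1:1, −20 °C
Reagents that add atoms: none
Why: Evans–Saksena reduction: the C4 hydroxyl exchanges onto boron and the hydride is passed within the complex to the β face of the C6 carbonyl, so the new hydroxyl is α, anti to the C4 hydroxyl (C6 S).

Step 10
Reactants: 15 (1R,4R,5S,6S)-dauc-8-ene-4,6-diol
Product: 16 (1R,4R,5S,6S,8R,9S)-8,9-epoxydaucane-4,6-diol
Conditions: VO(acac)2 (5 mol %), t-BuOOH (1.5 equiv), 2,6-lutidine (0.2 equiv), CH2Cl2, 0 °C to rt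
Reagents that add atoms: tert-butyl hydroperoxide, CC(C)(C)OO
Why: Vanadium-catalysed hydroxyl-directed epoxidation: the secondary C6 hydroxyl, homoallylic to the only alkene C8=C9, binds the vanadium peroxide and delivers oxygen to the α face, syn to itself, which sets C8 (R) and C9 (S).

Step 11
Reactants: 16 (1R,4R,5S,6S,8R,9S)-8,9-epoxydaucane-4,6-diol
Product: 19 (1R,4R,5S,6S,8R)-dauc-9-ene-4,6,8-triol, via hydroxy selenide 17 (not isolated), via selenoxide 18 (not isolated)
Conditions: (PhSe)2 (0.75 equiv), NaBH4 (1.6 equiv), EtOH, rt then 78 °C; then THF, 30% H2O2, 0 °C to rt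
Reagents that add atoms: none
Why: Benzeneselenolate opens the epoxide by SN2 attack at the less substituted C9, which leaves the C8–O bond and its configuration untouched, and after oxidation the selenoxide undergoes syn-elimination toward C10, the only neighbour with hydrogen, to give the C9=C10 tertiary allylic alcohol (epoxide to allylic alcohol transposition by selenoxide elimination).

Step 12
Reactants: 20 vanillic acid
Product: 22 4-{[tert-butyl(dimethyl)silyl]oxy}-3-methoxybenzoic acid, via bis-silylated vanillic acid 21 (not isolated)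
Conditions: TBSCl (2.5 equiv), imidazole (5 equiv), DMF, rt; then AcOH/THF/H2O, rt
Reagents that add atoms: tert-butyldimethylsilyl chloride, CC(C)(C)[Si](C)(C)Cl
Why: Silylation of phenol and acid followed by selective hydrolysis of the labile silyl ester leaves the phenol masked, so that it cannot compete as a nucleophile in step 13 (silyl ether protection).

Step 13
Reactants: 19 (1R,4R,5S,6S,8R)-dauc-9-ene-4,6,8-triol; 22 4-{[tert-butyl(dimethyl)silyl]oxy}-3-methoxybenzoic acid
Product: 23 (1R,4R,5S,6S,8R)-4,8-dihydroxydauc-9-en-6-yl 4-{[tert-butyl(dimethyl)silyl]oxy}-3-methoxybenzoate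
Conditions: DCC (1.5 equiv), DMAP (0.5 equiv), CH2Cl2, rt
Reagents that add atoms: none
Why: Steglich esterification acylates the only secondary alcohol, C6–OH, while the tertiary C4 and C8 alcohols are too hindered to react, and C6 keeps its configuration because the C6–O bond is not broken.

Step 14
Reactants: 23 (1R,4R,5S,6S,8R)-4,8-dihydroxydauc-9-en-6-yl 4-{[tert-butyl(dimethyl)silyl]oxy}-3-methoxybenzoate
Product: 24 (1R,4R,5S,6S,8R)-4,8-dihydroxydauc-9-en-6-yl 4-hydroxy-3-methoxybenzoate (CNP0243386.4)
Conditions: Bu4NF (1.1 equiv), AcOH (1.1 equiv), THF, 0 °C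
Reagents that add atoms: none
Why: Fluoride cleaves the aryl silyl ether far faster than it could touch the hindered benzoate, and acetic acid buffers the phenoxide so that no acyl migration or ester cleavage follows (silyl ether deprotection).

**Compound list**

1 | 3-methylcyclopent-2-en-1-one | CC1=CC(=O)CC1 | starting material
2 | 2-iodo-3-methylcyclopent-2-en-1-one | CC1=C(I)C(=O)CC1 | intermediate
3 | diisopropylzinc | CC(C)[Zn]C(C)C | starting material
4 | (1R)-2-iodo-3-methyl-1-(propan-2-yl)cyclopent-2-en-1-ol | CC1=C(I)[C@](O)(C(C)C)CC1 | intermediate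
5 | tigloyl chloride, (2E)-2-methylbut-2-enoyl chloride | C/C=C(\C)C(=O)Cl | starting material
6 | N,O-dimethylhydroxylamine hydrochloride | CNOC.Cl | starting material
7 | (2E)-N-methoxy-N,2-dimethylbut-2-enamide | C/C=C(\C)C(=O)N(C)OC | intermediate
8 | lithium (1R)-2-lithio-3-methyl-1-(propan-2-yl)cyclopent-2-en-1-olate (dilithiated cyclopentenol) | [Li]C1=C(C)CC[C@@]1(O[Li])C(C)C | intermediate
9 | (2E)-1-[(5R)-5-hydroxy-2-methyl-5-(propan-2-yl)cyclopent-1-en-1-yl]-2-methylbut-2-en-1-one | C/C=C(\C)C(=O)C1=C(C)CC[C@@]1(O)C(C)C | intermediate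
10 | dipotassium salt of the C4 alkoxide and (1E)-dienolate of 9 | C=C/C(C)=C(/O[K])C1=C(C)CC[C@@]1(O[K])C(C)C | intermediate
11 | (1R)-2-[(1E)-1-{[tert-butyl(dimethyl)silyl]oxy}-2-methylbuta-1,3-dien-1-yl]-3-methyl-1-(propan-2-yl)cyclopent-2-en-1-ol (silyloxy trans to vinyl, cyclopentenyl cis to vinyl) | C=C/C(C)=C(/O[Si](C)(C)C(C)(C)C)C1=C(C)CC[C@@]1(O)C(C)C | intermediate
12 | (1R)-2-[(1S,2R)-1-{[tert-butyl(dimethyl)silyl]oxy}-2-ethenyl-2-methylcyclopropyl]-3-methyl-1-(propan-2-yl)cyclopent-2-en-1-ol (vinyl and cyclopentenyl cis on the cyclopropane) | C=C[C@@]1(C)C[C@@]1(O[Si](C)(C)C(C)(C)C)C2=C(C)CC[C@@]2(O)C(C)C | intermediate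
13 | (1R,4R)-6-{[tert-butyl(dimethyl)silyl]oxy}dauca-5,8-dien-4-ol (hydroazulene; C5=C6 silyl enol ether, C8=C9 with methyl on C8) | CC1=CC[C@@]2(C)CC[C@@](O)(C(C)C)C2=C(O[Si](C)(C)C(C)(C)C)C1 | intermediate
14 | (1R,4R,5R)-4-hydroxydauc-8-en-6-one (trans-fused, H-5 α) | CC1=CC[C@@]2(C)CC[C@@](O)(C(C)C)[C@@H]2C(=O)C1 | intermediate
15 | (1R,4R,5S,6S)-dauc-8-ene-4,6-diol (4β-OH, 6α-OH) | CC1=CC[C@@]2(C)CC[C@@](O)(C(C)C)[C@@H]2[C@@H](O)C1 | intermediate
16 | (1R,4R,5S,6S,8R,9S)-8,9-epoxydaucane-4,6-diol (α-epoxide) | C[C@]12O[C@H]1C[C@@]3(C)CC[C@@](O)(C(C)C)[C@@H]3[C@@H](O)C2 | intermediate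
17 | (1R,4R,5S,6S,8R,9R)-9-(phenylselanyl)daucane-4,6,8-triol (8α-OH, 9β-SePh) | O[C@H]2C[C@@](C)(O)[C@H]([Se]c1ccccc1)C[C@@]3(C)CC[C@@](O)(C(C)C)[C@H]23 | intermediate
18 | selenoxide of 17 (mixture at selenium) | O[C@H]2C[C@@](C)(O)[C@H]([Se](=O)c1ccccc1)C[C@@]3(C)CC[C@@](O)(C(C)C)[C@H]23 | intermediate
19 | (1R,4R,5S,6S,8R)-dauc-9-ene-4,6,8-triol | O[C@H]2C[C@@](C)(O)C=C[C@@]3(C)CC[C@@](O)(C(C)C)[C@H]23 | intermediate
20 | vanillic acid | COc1cc(C(=O)O)ccc1O | starting material
21 | tert-butyldimethylsilyl 4-{[tert-butyl(dimethyl)silyl]oxy}-3-methoxybenzoate | COc1cc(C(=O)O[Si](C)(C)C(C)(C)C)ccc1O[Si](C)(C)C(C)(C)C | intermediate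
22 | 4-{[tert-butyl(dimethyl)silyl]oxy}-3-methoxybenzoic acid | COc1cc(C(=O)O)ccc1O[Si](C)(C)C(C)(C)C | intermediate
23 | (1R,4R,5S,6S,8R)-4,8-dihydroxydauc-9-en-6-yl 4-{[tert-butyl(dimethyl)silyl]oxy}-3-methoxybenzoate | COc1cc(C(=O)O[C@H]2C[C@@](C)(O)C=C[C@@]3(C)CC[C@@](O)(C(C)C)[C@H]23)ccc1O[Si](C)(C)C(C)(C)C | intermediate
24 | (1R,4R,5S,6S,8R)-4,8-dihydroxydauc-9-en-6-yl 4-hydroxy-3-methoxybenzoate (CNP0243386.4) | COc1cc(C(=O)O[C@H]2C[C@@](C)(O)C=C[C@@]3(C)CC[C@@](O)(C(C)C)[C@H]23)ccc1O | target

**Step count and risks**

Total steps: 14. Longest linear sequence: 12 steps (steps 1, 2, 4–11, 13 and 14, from compound 1).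

Steps most likely to fail:

Step 6. The zinc alkoxide may steer the carbenoid to the allylic ring alkene C5=C1 instead of the enol ether, or the enol ether may react through its other rotamer and give the diastereomeric cyclopropane, which would end as the C1 epimer after step 7. The fallback sets out from 11 and replaces hydroxyl direction by reagent control. N-(Trimethylsilyl)imidazole in CH2Cl2 should give the C4 trimethylsilyl ether of the dienol ether F1, which has no alkoxide to draw the carbenoid to C5=C1. Cyclopropanation of its enol ether with the zinc carbenoid from Et2Zn/CH2I2 modified by a stoichiometric chiral dipeptide (N-Boc-valyl-proline methyl ester, the antipode matched to the (1S,2R) ring) should give the trimethylsilyl-protected cyclopropane F2. K2CO3 in MeOH then removes the trimethylsilyl group and the route is rejoined at 12.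

Step 5. Deprotonation may occur at the ring methyl or ring CH2 instead of the tiglyl methyl, the intermediate alkoxide may add to the enone in an oxa-Michael ring closure before the dienolate forms, or the enol ether may form with the wrong geometry, which would lead to a trans-divinylcyclopropane that does not rearrange at 110 °C. The fallback sets out from 4 and moves the acidic site. Commercial 2-methylbut-3-enoic acid F3 is coupled with 6 (carbodiimide, DMAP) to its Weinreb amide, N-methoxy-N,2-dimethylbut-3-enamide F4. The dilithiated cyclopentenol 8, made from 4 as in step 4, is acylated with it to give the β,γ-unsaturated ketone 1-[(5R)-5-hydroxy-2-methyl-5-(propan-2-yl)cyclopent-1-en-1-yl]-2-methylbut-3-en-1-one F5. Its α-hydrogen, activated by both the carbonyl and the vinyl group, is removed far faster than any γ-hydrogen, so KN(SiMe3)2/TBSCl at −78 °C should give the same dienolate without competition and the route is rejoined at 11.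

Step 2. A secondary dialkylzinc may reduce the ketone by β-hydride transfer instead of adding, or add with insufficient facial selectivity. The fallback sets out from 2 and replaces asymmetric catalysis by resolution. iPrMgCl with anhydrous CeCl3 in THF at −78 °C should give racemic 2-iodo-3-methyl-1-(propan-2-yl)cyclopent-2-en-1-ol F6 by clean 1,2-addition. Preparative chromatography on a chiral stationary phase then separates the (1R)-alcohol, at which the route is rejoined (compound 4), from the (1S)-enantiomer F7, which is discarded.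

**Further compounds**

F1 | step 6 | C4 trimethylsilyl ether of 11, {[(1R)-2-[(1E)-1-{[tert-butyl(dimethyl)silyl]oxy}-2-methylbuta-1,3-dien-1-yl]-3-methyl-1-(propan-2-yl)cyclopent-2-en-1-yl]oxy}(trimethyl)silane | C=C/C(C)=C(/O[Si](C)(C)C(C)(C)C)C1=C(C)CC[C@@]1(O[Si](C)(C)C)C(C)C
F2 | step 6 | C4 trimethylsilyl ether of 12 | C=C[C@@]1(C)C[C@@]1(O[Si](C)(C)C(C)(C)C)C2=C(C)CC[C@@]2(O[Si](C)(C)C)C(C)C
F3 | step 5 | 2-methylbut-3-enoic acid (racemic, purchased) | C=CC(C)C(=O)O
F4 | step 5 | N-methoxy-N,2-dimethylbut-3-enamide (racemic) | C=CC(C)C(=O)N(C)OC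
F5 | step 5 | 1-[(5R)-5-hydroxy-2-methyl-5-(propan-2-yl)cyclopent-1-en-1-yl]-2-methylbut-3-en-1-one (both epimers at the α-carbon) | C=CC(C)C(=O)C1=C(C)CC[C@@]1(O)C(C)C
F6 | step 2 | racemic 2-iodo-3-methyl-1-(propan-2-yl)cyclopent-2-en-1-ol | CC1=C(I)C(O)(C(C)C)CC1
F7 | step 2 | (1S)-2-iodo-3-methyl-1-(propan-2-yl)cyclopent-2-en-1-ol | CC1=C(I)[C@@](O)(C(C)C)CC1
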